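## Retrosynthetic overview

1. Target ⇐ desilylation, oxidation of the prenyl end (C14=C15 → C13=C14 with C15–OH), and reduction/senecioylation at C8 of a macrocyclic epoxy-enone.
2. 11-membered ring (formed second): C1–C11 bond made by attack of the C10=C11 π-bond of a dienolate on a C1–C3 allyl cation equivalent (allyl–Pd from an allylic acetate). This is the humulene-type C1→C11 closure of a geranylgeranyl chain; it creates quaternary C11 and the E-C9=C10 alkene in one step.
3. Acyclic C20 precursor ⇐ epoxy aldehyde (C1–C8) + geranyl chloride (C9–C15 with its methyls), joined at C8–C9 by α-selective geranylbarium addition, then oxidation.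
4. Oxirane (formed first): oxygen transfer to the 6,7-alkene by Sharpless epoxidation of the C8 allylic alcohol (from SeO2 oxidation).
5. C1–C7 unit ⇐ but-2-yne-1,4-diol + homoprenyl Grignard; anti-carbomagnesiation fixes the trisubstituted C2=C3 alkene.

Assumption: locants C1–C15 in the comments are geranylgeranyl-type (ring = C1–C11, oxirane = C6/C7, ester carbon = C8, quaternary carbon = C11, C3′ = the CH2O carbon on C3). In the bicyclic names, C1/C2/C5/C8/C11 correspond to skeletal C7/C8/C11/C3/C6. TBS = tert-butyldimethylsilyl. The macrocyclisation and the C8 reduction rest on conformational models, not on precedent for this ring system.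

## Route

Step 1
Reactants: 1 5-bromo-2-methylpent-2-ene; 2 but-2-yne-1,4-diol
Product: 6 (2E)-2-(4-methylpent-3-en-1-yl)but-2-ene-1,4-diol, via homoprenylmagnesium bromide 3 (not isolated), via butynediol bis(chloromagnesium) alkoxide 4 (not isolated), via vinylmagnesium chelate 5 (not isolated)
Conditions: 1, Mg, THF; 2, i-PrMgCl (2 equiv), THF, 0 °C; then 3 (1.6 equiv), CuI (10 mol %), THF, reflux; 1 M HCl
Reagents that add atoms: none
Why: CuI-catalysed anti-carbomagnesiation of a propargylic alkoxide (Duboudin/Fallis type) puts the alkyl group on the proximal alkyne carbon and Mg on the distal one inside a five-membered chelate, so protonolysis gives only the E-diol in which the future C1 is cis to the chain (the ring-cis C2=C3 geometry of the target).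

Step 2
Reactants: 6 (2E)-2-(4-methylpent-3-en-1-yl)but-2-ene-1,4-diol
Product: 7 (2E)-4-hydroxy-3-(4-methylpent-3-en-1-yl)but-2-en-1-yl acetate
Conditions: vinyl acetate, lipase PS (Amano), MTBE, rt
Reagents that add atoms: vinyl acetate, CC(=O)OC=C
Why: Lipase-catalysed irreversible transesterification acylates the less hindered primary allylic OH (on the CH= side) rather than the OH next to the fully substituted alkene carbon, placing the future Pd leaving group on C1.

Step 3
Reactants: 7 (2E)-4-hydroxy-3-(4-methylpent-3-en-1-yl)but-2-en-1-yl acetate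
Product: 8 (2E)-4-(TBS-oxy)-3-(4-methylpent-3-en-1-yl)but-2-en-1-yl acetate
Conditions: TBSCl, imidazole, CH2Cl2, 0 °C → rt
Reagents that add atoms: TBSCl, CC(C)(C)[Si](C)(C)Cl
Why: Standard imidazole-promoted silylation of the remaining primary alcohol (C3′–OH), which must stay masked until the last step.

Step 4
Reactants: 8 (2E)-4-(TBS-oxy)-3-(4-methylpent-3-en-1-yl)but-2-en-1-yl acetate
Product: 9 (2E,6E)-3-(TBS-oxymethyl)-8-hydroxy-7-methylocta-2,6-dien-1-yl acetate
Conditions: SeO2 (0.3 equiv), t-BuOOH, salicylic acid (cat.), CH2Cl2, rt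
Reagents that add atoms: tert-butyl hydroperoxide, CC(C)(C)OO (oxygen, relayed through catalytic SeO2, O=[Se]=O)
Why: Sharpless SeO2/t-BuOOH allylic oxidation (ene reaction then [2,3]-shift) hydroxylates the E-methyl of the electron-rich terminal alkene as in geranyl acetate; the C2=C3 alkene is deactivated by its two allylic oxygens.

Step 5
Reactants: 9 (2E,6E)-3-(TBS-oxymethyl)-8-hydroxy-7-methylocta-2,6-dien-1-yl acetate
Product: 10 (2E)-3-(TBS-oxymethyl)-5-[(2S,3S)-3-(hydroxymethyl)-3-methyloxiran-2-yl]pent-2-en-1-yl acetate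
Conditions: Ti(OiPr)4 (10 mol %), L-(+)-diethyl tartrate (12 mol %), t-BuOOH, 4 Å MS, CH2Cl2, −25 °C
Reagents that add atoms: tert-butyl hydroperoxide, CC(C)(C)OO
Why: Katsuki–Sharpless asymmetric epoxidation of the E-trisubstituted allylic alcohol; L-(+)-tartrate delivers oxygen to the face that gives the (2S,3S)-epoxy alcohol, which is the 6S,7R oxirane of the target, and the other alkenes carry no free allylic OH.

Step 6
Reactants: 10 (2E)-3-(TBS-oxymethyl)-5-[(2S,3S)-3-(hydroxymethyl)-3-methyloxiran-2-yl]pent-2-en-1-yl acetate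
Product: 11 (2E)-3-(TBS-oxymethyl)-5-[(2S,3R)-3-formyl-3-methyloxiran-2-yl]pent-2-en-1-yl acetate
Conditions: TEMPO (10 mol %), PhI(OAc)2, CH2Cl2, rt
Reagents that add atoms: none
Why: TEMPO/PhI(OAc)2 oxidation of a primary alcohol gives the α-quaternary epoxy aldehyde, which cannot enolise or epimerise.

Step 7
Reactants: 11 (2E)-3-(TBS-oxymethyl)-5-[(2S,3R)-3-formyl-3-methyloxiran-2-yl]pent-2-en-1-yl acetate; 12 geranyl chloride, (2E)-1-chloro-3,7-dimethylocta-2,6-diene
Product: 14 (2E)-3-(TBS-oxymethyl)-5-{(2S,3S)-3-[(3E)-1-hydroxy-4,8-dimethylnona-3,7-dien-1-yl]-3-methyloxiran-2-yl}pent-2-en-1-yl acetate (both carbinol epimers), via geranylbarium chloride 13 (not isolated)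
Conditions: BaI2, lithium biphenylide (2 equiv), THF, rt; 12, −78 °C; then 11, −78 °C; H2O
Reagents that add atoms: none
Why: Yamamoto allylbarium addition reacts at the α-carbon with retention of the E-alkene, giving the linear C8–C9 bond; the aldehyde outruns the acetate at −78 °C and the new carbinol centre is unselective but is removed in step 8.

Step 8
Reactants: 14 (2E)-3-(TBS-oxymethyl)-5-{(2S,3S)-3-[(3E)-1-hydroxy-4,8-dimethylnona-3,7-dien-1-yl]-3-methyloxiran-2-yl}pent-2-en-1-yl acetate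
Product: 15 (2E)-3-(TBS-oxymethyl)-5-{(2S,3R)-3-[(3E)-4,8-dimethylnona-3,7-dienoyl]-3-methyloxiran-2-yl}pent-2-en-1-yl acetate
Conditions: Dess–Martin periodinane, CH2Cl2, 0 °C → rt
Reagents that add atoms: none
Why: Dess–Martin oxidation under neutral conditions gives the β,γ-unsaturated ketone without conjugation, so the 10E geometry is kept for the next step.

Step 9
Reactants: 15 (2E)-3-(TBS-oxymethyl)-5-{(2S,3R)-3-[(3E)-4,8-dimethylnona-3,7-dienoyl]-3-methyloxiran-2-yl}pent-2-en-1-yl acetate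
Product: 17 (1R,3E,5S,7E,11S)-8-(TBS-oxymethyl)-1,5-dimethyl-5-(4-methylpent-3-en-1-yl)-12-oxabicyclo[9.1.0]dodeca-3,7-dien-2-one, via lithium dienolate 16 (not isolated)
Conditions: LiHMDS (1.05 equiv), THF, −78 °C; then slow addition (8 h) to Pd(PPh3)4 (10 mol %), THF, 50 °C, 2 mM
Reagents that add atoms: none
Why: Proposed new method: an intramolecular vinylogous (γ-selective) Tsuji–Trost allylation in which Pd(0) ionises the primary allylic acetate to a C1–C3 allyl cation equivalent (alkene geometry kept, because the disubstituted terminus isomerises slowly) and the Z(O),10E-lithium dienolate bonds to C1 through its γ-carbon C11; the competing α-mode would need a nine-membered ring holding a Z-alkene, a trans-oxirane and the enolate carbon, whereas γ-attack from the s-trans dienolate gives the conjugated E-enone in the strain-poorer 11-membered ring; Li+ bridging the enolate and oxirane oxygens holds C7–O syn to C8–O, so the tether crosses the dienolate face on which C6 lies, and with the 10E geometry (methyl inside, chain outside) this face gives 11S; the closest known reactions are Pd-catalysed macrocyclisations of stabilised carbanions onto allylic acetates and γ-alkylations of extended enolates.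

Step 10
Reactants: 17 (1R,3E,5S,7E,11S)-8-(TBS-oxymethyl)-1,5-dimethyl-5-(4-methylpent-3-en-1-yl)-12-oxabicyclo[9.1.0]dodeca-3,7-dien-2-one; 18 3-methylbut-2-enoyl chloride
Product: 20 (1R,2R,3E,5S,7E,11S)-8-(TBS-oxymethyl)-1,5-dimethyl-5-(4-methylpent-3-en-1-yl)-12-oxabicyclo[9.1.0]dodeca-3,7-dien-2-yl 3-methylbut-2-enoate, via potassium alkoxide 19 (not isolated)
Conditions: K-Selectride (1.1 equiv), THF, −78 °C; then 18 (1.5 equiv), −78 → 0 °C
Reagents that add atoms: none
Why: 1,2-reduction of the hindered enone by a bulky, non-chelating hydride from the open outer face of the conformer with the oxirane C–O anti to C=O (Cornforth-type dipole model) gives the 8R (bicyclic 2R) alkoxide, which is O-acylated in the same flask with retention; conjugate reduction is blocked by the neopentyl β-carbon.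

Step 11
Reactants: 20 (1R,2R,3E,5S,7E,11S)-8-(TBS-oxymethyl)-1,5-dimethyl-5-(4-methylpent-3-en-1-yl)-12-oxabicyclo[9.1.0]dodeca-3,7-dien-2-yl 3-methylbut-2-enoate
Product: 23 (1R,2R,3E,5S,7E,11S)-8-(TBS-oxymethyl)-5-[(2E)-4-hydroxy-4-methylpent-2-en-1-yl]-1,5-dimethyl-12-oxabicyclo[9.1.0]dodeca-3,7-dien-2-yl 3-methylbut-2-enoate, via hydroxy selenide 21 (not isolated), via selenoxide 22 (not isolated)
Conditions: N-(phenylseleno)phthalimide (1.2 equiv), H2O (3 equiv), CSA (5 mol %), CH2Cl2, 0 °C → rt; then 30% H2O2, pyridine, 0 °C → rt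
Reagents that add atoms: water, O
Why: Markovnikov hydroxyselenation picks the most electron-rich alkene (the prenyl end) and puts OH on C15; selenoxide syn-elimination (Sharpless–Reich) can only go toward C13 because C15 has no hydrogen, giving the E-allylic tertiary alcohol.

Step 12
Reactants: 23 (1R,2R,3E,5S,7E,11S)-8-(TBS-oxymethyl)-5-[(2E)-4-hydroxy-4-methylpent-2-en-1-yl]-1,5-dimethyl-12-oxabicyclo[9.1.0]dodeca-3,7-dien-2-yl 3-methylbut-2-enoate
Product: 24 (1R,2R,3E,5S,7E,11S)-8-(hydroxymethyl)-5-[(2E)-4-hydroxy-4-methylpent-2-en-1-yl]-1,5-dimethyl-12-oxabicyclo[9.1.0]dodeca-3,7-dien-2-yl 3-methylbut-2-enoate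
Conditions: HF·pyridine, pyridine, THF, 0 °C → rt
Reagents that add atoms: none
Why: Buffered fluoride desilylation of the primary allylic silyl ether leaves the oxirane, the ester and the tertiary allylic alcohol untouched; the product is kept cold to avoid Cope rearrangement of its 1,5-diene.

## Compound list

1 | 5-bromo-2-methylpent-2-ene | CC(C)=CCCBr | starting material
2 | but-2-yne-1,4-diol | OCC#CCO | starting material
3 | (4-methylpent-3-en-1-yl)magnesium bromide | CC(C)=CCC[Mg]Br | intermediate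
4 | bis(chloromagnesium) but-2-yne-1,4-diolate | Cl[Mg]OCC#CCO[Mg]Cl | intermediate
5 | vinylmagnesium chelate (2,5-dihydro-1,2-oxamagnesole; Mg cis to the ring CH2O) | Cl[Mg]OCC1=C(CCC=C(C)C)CO[Mg]1 | intermediate
6 | (2E)-2-(4-methylpent-3-en-1-yl)but-2-ene-1,4-diol | OC/C=C(/CO)CCC=C(C)C | intermediate
7 | (2E)-4-hydroxy-3-(4-methylpent-3-en-1-yl)but-2-en-1-yl acetate | CC(=O)OC/C=C(/CO)CCC=C(C)C | intermediate
8 | (2E)-4-(TBS-oxy)-3-(4-methylpent-3-en-1-yl)but-2-en-1-yl acetate | CC(=O)OC/C=C(/CO[Si](C)(C)C(C)(C)C)CCC=C(C)C | intermediate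
9 | (2E,6E)-3-(TBS-oxymethyl)-8-hydroxy-7-methylocta-2,6-dien-1-yl acetate | CC(=O)OC/C=C(/CO[Si](C)(C)C(C)(C)C)CC/C=C(\C)CO | intermediate
10 | (2E)-3-(TBS-oxymethyl)-5-[(2S,3S)-3-(hydroxymethyl)-3-methyloxiran-2-yl]pent-2-en-1-yl acetate | CC(=O)OC/C=C(/CO[Si](C)(C)C(C)(C)C)CC[C@@H]1O[C@]1(CO)C | intermediate
11 | (2E)-3-(TBS-oxymethyl)-5-[(2S,3R)-3-formyl-3-methyloxiran-2-yl]pent-2-en-1-yl acetate | CC(=O)OC/C=C(/CO[Si](C)(C)C(C)(C)C)CC[C@@H]1O[C@]1(C=O)C | intermediate
12 | geranyl chloride, (2E)-1-chloro-3,7-dimethylocta-2,6-diene | CC(C)=CCC/C(C)=C/CCl | starting material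
13 | geranylbarium chloride | CC(C)=CCC/C(C)=C/C[Ba]Cl | intermediate
14 | (2E)-3-(TBS-oxymethyl)-5-{(2S,3S)-3-[(3E)-1-hydroxy-4,8-dimethylnona-3,7-dien-1-yl]-3-methyloxiran-2-yl}pent-2-en-1-yl acetate (both carbinol epimers) | CC(=O)OC/C=C(/CO[Si](C)(C)C(C)(C)C)CC[C@@H]1O[C@]1(C(O)C/C=C(\C)CCC=C(C)C)C | intermediate
15 | (2E)-3-(TBS-oxymethyl)-5-{(2S,3R)-3-[(3E)-4,8-dimethylnona-3,7-dienoyl]-3-methyloxiran-2-yl}pent-2-en-1-yl acetate | CC(=O)OC/C=C(/CO[Si](C)(C)C(C)(C)C)CC[C@@H]1O[C@]1(C(=O)C/C=C(\C)CCC=C(C)C)C | intermediate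
16 | lithium (1Z,3E)-dienolate of 15 (O–Li on C8, C8=C9 and C10=C11 double bonds) | CC(=O)OC/C=C(/CO[Si](C)(C)C(C)(C)C)CC[C@@H]1O[C@]1(/C(O[Li])=C/C=C(\C)CCC=C(C)C)C | intermediate
17 | (1R,3E,5S,7E,11S)-8-(TBS-oxymethyl)-1,5-dimethyl-5-(4-methylpent-3-en-1-yl)-12-oxabicyclo[9.1.0]dodeca-3,7-dien-2-one | O=C1/C=C/[C@@](C)(CCC=C(C)C)C/C=C(/CO[Si](C)(C)C(C)(C)C)CC[C@@H]2O[C@]21C | intermediate
18 | 3-methylbut-2-enoyl chloride | CC(C)=CC(Cl)=O | starting material
19 | potassium (1R,2R,3E,5S,7E,11S)-8-(TBS-oxymethyl)-1,5-dimethyl-5-(4-methylpent-3-en-1-yl)-12-oxabicyclo[9.1.0]dodeca-3,7-dien-2-olate | [K]O[C@@H]1/C=C/[C@@](C)(CCC=C(C)C)C/C=C(/CO[Si](C)(C)C(C)(C)C)CC[C@@H]2O[C@]21C | intermediate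
20 | (1R,2R,3E,5S,7E,11S)-8-(TBS-oxymethyl)-1,5-dimethyl-5-(4-methylpent-3-en-1-yl)-12-oxabicyclo[9.1.0]dodeca-3,7-dien-2-yl 3-methylbut-2-enoate | CC(C)=CC(=O)O[C@@H]1/C=C/[C@@](C)(CCC=C(C)C)C/C=C(/CO[Si](C)(C)C(C)(C)C)CC[C@@H]2O[C@]21C | intermediate
21 | (1R,2R,3E,5S,7E,11S)-8-(TBS-oxymethyl)-5-[4-hydroxy-4-methyl-3-(phenylselanyl)pentyl]-1,5-dimethyl-12-oxabicyclo[9.1.0]dodeca-3,7-dien-2-yl 3-methylbut-2-enoate (both selenide epimers) | CC(C)=CC(=O)O[C@@H]1/C=C/[C@@](C)(CCC([Se]c3ccccc3)C(C)(C)O)C/C=C(/CO[Si](C)(C)C(C)(C)C)CC[C@@H]2O[C@]21C | intermediate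
22 | corresponding selenoxide, 5-[4-hydroxy-4-methyl-3-(phenylseleninyl)pentyl] analogue of 21 | CC(C)=CC(=O)O[C@@H]1/C=C/[C@@](C)(CCC([Se](=O)c3ccccc3)C(C)(C)O)C/C=C(/CO[Si](C)(C)C(C)(C)C)CC[C@@H]2O[C@]21C | intermediate
23 | (1R,2R,3E,5S,7E,11S)-8-(TBS-oxymethyl)-5-[(2E)-4-hydroxy-4-methylpent-2-en-1-yl]-1,5-dimethyl-12-oxabicyclo[9.1.0]dodeca-3,7-dien-2-yl 3-methylbut-2-enoate | CC(C)=CC(=O)O[C@@H]1/C=C/[C@@](C)(C/C=C/C(C)(C)O)C/C=C(/CO[Si](C)(C)C(C)(C)C)CC[C@@H]2O[C@]21C | intermediate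
24 | (1R,2R,3E,5S,7E,11S)-8-(hydroxymethyl)-5-[(2E)-4-hydroxy-4-methylpent-2-en-1-yl]-1,5-dimethyl-12-oxabicyclo[9.1.0]dodeca-3,7-dien-2-yl 3-methylbut-2-enoate | CC(C)=CC(=O)O[C@@H]1/C=C/[C@@](C)(C/C=C/C(C)(C)O)C/C=C(/CO)CC[C@@H]2O[C@]21C | target

## Step count and risks

Total step count: 12. Longest linear sequence: 12 (1/2 → 24; 12 and 18 enter as purchased reagents).

Three steps most likely to fail:

Step 9 (macrocyclisation). The dienolate may react through its α-carbon (nine-membered ring), give the wrong C11 epimer, or oligomerise. Fallback, setting out from 10 and coming back at 17: give up the C1–C11 closure and close the ring at C8–C9 instead. Pd(0)/amine-catalysed α-allylation of commercial 2,6-dimethylhept-5-enal (melonal, CC(C)=CCCC(C)C=O) with the allylic acetate of 10 (Pd(PPh3)4, benzhydrylamine, the TRIP phosphoric acid enantiomer that gives 2S, MTBE, 40 °C) gives the α-quaternary aldehyde F1. Takai iodo-olefination (CHI3, CrCl2, THF) gives the E-vinyl iodide F2. TEMPO/PhI(OAc)2 oxidation gives the epoxy aldehyde F3. Nozaki–Hiyama–Kishi macrocyclisation (CrCl2, cat. NiCl2, DMSO/THF, high dilution) gives the macrocyclic allylic alcohol F4 as C2 epimers, and Dess–Martin oxidation of F4 gives 17.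

Step 10 (C8 configuration and in-flask acylation). If the chelated conformer reacts, the 8S alkoxide and hence the C2 epimer of 20 will form. Fallback, setting out from 17 and coming back at 20: reduce deliberately under chelation control (Zn(BH4)2, Et2O, −20 °C; hydride anti to the oxirane carbon in the O,O-chelate) to the 2S alcohol F5, then esterify with inversion by a Mitsunobu reaction (3-methylbut-2-enoic acid, PPh3, DIAD, toluene, 0 °C) to reach 20.

Step 11 (late side-chain oxidation). PhSe+ may also touch the ring alkene, or the catalytic acid may open the oxirane. Fallback, setting out from 20 and coming back at 23: Schenck ene photo-oxygenation (O2, tetraphenylporphyrin, hν, CH2Cl2, 0 °C) gives the tertiary allylic hydroperoxide F6 together with its secondary regioisomer, which is separated; PPh3 reduction of F6 gives 23.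

Further compounds

F1 | step 9 | (2S,4E)-5-(TBS-oxymethyl)-7-[(2S,3S)-3-(hydroxymethyl)-3-methyloxiran-2-yl]-2-methyl-2-(4-methylpent-3-en-1-yl)hept-4-enal | O=C[C@@](C)(CCC=C(C)C)C/C=C(/CO[Si](C)(C)C(C)(C)C)CC[C@@H]1O[C@]1(CO)C
F2 | step 9 | {(2S,3S)-3-[(3E,6S,7E)-3-(TBS-oxymethyl)-8-iodo-6-methyl-6-(4-methylpent-3-en-1-yl)octa-3,7-dien-1-yl]-2-methyloxiran-2-yl}methanol | I/C=C/[C@@](C)(CCC=C(C)C)C/C=C(/CO[Si](C)(C)C(C)(C)C)CC[C@@H]1O[C@]1(CO)C
F3 | step 9 | (2R,3S)-3-[(3E,6S,7E)-3-(TBS-oxymethyl)-8-iodo-6-methyl-6-(4-methylpent-3-en-1-yl)octa-3,7-dien-1-yl]-2-methyloxirane-2-carbaldehyde | I/C=C/[C@@](C)(CCC=C(C)C)C/C=C(/CO[Si](C)(C)C(C)(C)C)CC[C@@H]1O[C@]1(C=O)C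
F4 | step 9 | (1S,3E,5S,7E,11S)-8-(TBS-oxymethyl)-1,5-dimethyl-5-(4-methylpent-3-en-1-yl)-12-oxabicyclo[9.1.0]dodeca-3,7-dien-2-ol (both C2 epimers) | OC1/C=C/[C@@](C)(CCC=C(C)C)C/C=C(/CO[Si](C)(C)C(C)(C)C)CC[C@@H]2O[C@]21C
F5 | step 10 | (1S,2S,3E,5S,7E,11S)-8-(TBS-oxymethyl)-1,5-dimethyl-5-(4-methylpent-3-en-1-yl)-12-oxabicyclo[9.1.0]dodeca-3,7-dien-2-ol | O[C@H]1/C=C/[C@@](C)(CCC=C(C)C)C/C=C(/CO[Si](C)(C)C(C)(C)C)CC[C@@H]2O[C@]21C
F6 | step 11 | (1R,2R,3E,5S,7E,11S)-8-(TBS-oxymethyl)-5-[(2E)-4-hydroperoxy-4-methylpent-2-en-1-yl]-1,5-dimethyl-12-oxabicyclo[9.1.0]dodeca-3,7-dien-2-yl 3-methylbut-2-enoate | CC(C)=CC(=O)O[C@@H]1/C=C/[C@@](C)(C/C=C/C(C)(C)OO)C/C=C(/CO[Si](C)(C)C(C)(C)C)CC[C@@H]2O[C@]21C
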